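**Assumption:** the target SMILES is read as (5E,7Z,12R,14Z) in prostanoid numbering, and (Z)-oct-2-en-1-ol and (R)-4-(TBSO)cyclopent-2-enone are taken as purchasable.

## Retrosynthetic overview

1. Target ⇒ desilylation, then C7=C8 disconnection by aldol condensation between the C8 enolate of a 2-bromo-4-silyloxy-cyclopentenone and methyl (E)-7-oxohept-5-enoate (5E pre-set in the aldehyde).
2. Bromoenone ⇒ epoxy-ketone opening/dehydration with HBr from (S)-4-hydroxy-4-[(Z)-oct-2-enyl]cyclopentenone, because Br2 would attack the 14Z olefin.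
3. Hydroxy-enone ⇒ (R)-4-(TBSO)cyclopentenone by anti 1,2-addition of a (Z)-oct-2-enyl barium reagent, then desilylation and allylic oxidation; the C4 centre relays chirality to C12 and is then erased.
4. Enal ⇒ cross-metathesis of methyl hex-5-enoate with crotonaldehyde.
5. Ring formation: none. The only ring (cyclopentenone) is present in the chiral starting material throughout.

## Forward route

**Step 1**
Reactants: 1, (Z)-oct-2-en-1-ol
Product: 2, (Z)-1-chlorooct-2-ene
Conditions: MsCl, LiCl, 2,4,6-collidine, DMF, 0 °C
Reagents that add atoms: LiCl, [Li+].[Cl-] (chloride source; MsCl only activates)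
Why: Collington–Meyers chlorination; the in situ allylic mesylate is displaced SN2 by chloride without allylic transposition, so the Z olefin is kept.

**Step 2**
Reactants: 2, (Z)-1-chlorooct-2-ene; 3, (R)-4-(tert-butyldimethylsilyloxy)cyclopent-2-en-1-one
Product: 4, (1S,4R)-4-(tert-butyldimethylsilyloxy)-1-[(Z)-oct-2-en-1-yl]cyclopent-2-en-1-ol (OH cis to OTBS)
Conditions: Ba* (BaI2, 2 Li biphenylide), THF; 2, –78 °C; then 3, –78 °C
Reagents that add atoms: none
Why: Yamamoto allylbarium addition is α-selective, 1,2-selective and retains Z geometry at –78 °C; attack anti to the C4 silyloxy group sets the tertiary carbinol (future C12), and the minor diastereomer is removed by chromatography.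

**Step 3**
Reactants: 4
Product: 5, (1S,4R)-1-[(Z)-oct-2-en-1-yl]cyclopent-2-ene-1,4-diol (cis diol)
Conditions: TBAF, THF, 0 °C
Reagents that add atoms: none
Why: Fluoride desilylation of the secondary TBS ether; no stereocentre is touched.

**Step 4**
Reactants: 5
Product: 6, (S)-4-hydroxy-4-[(Z)-oct-2-en-1-yl]cyclopent-2-en-1-one
Conditions: activated MnO2, CH2Cl2, rt
Reagents that add atoms: none
Why: Chemoselective allylic oxidation of the secondary alcohol; the tertiary allylic alcohol cannot oxidise, so the relay stereocentre is erased and only C12 remains.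

**Step 5**
Reactants: 6
Product: 7, (1S,4S,5R)-4-hydroxy-4-[(Z)-oct-2-en-1-yl]-6-oxabicyclo[3.1.0]hexan-2-one (epoxide drawn syn to OH; either epoxide epimer converges in step 6)
Conditions: 30% H2O2, NaOH (cat.), MeOH, –20 → 0 °C
Reagents that add atoms: hydrogen peroxide, OO
Why: Weitz–Scheffer nucleophilic epoxidation attacks only the electron-poor enone and leaves the isolated Z olefin alone; the epoxide stereocentres are transient.

**Step 6**
Reactants: 7
Product: 8, (S)-2-bromo-4-hydroxy-4-[(Z)-oct-2-en-1-yl]cyclopent-2-en-1-one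
Conditions: 48% aq. HBr, acetone, 0 °C → rt
Reagents that add atoms: hydrogen bromide, Br
Why: Bromide opens the epoxy ketone at the α-carbon (the β-carbon is neopentyl) and the α-bromo-β-hydroxy ketone dehydrates to the α-bromoenone, as in the corresponding chloroenone preparations; C12 is not involved.

**Step 7**
Reactants: 8
Product: 9, (S)-2-bromo-4-[(Z)-oct-2-en-1-yl]-4-(trimethylsilyloxy)cyclopent-2-en-1-one
Conditions: TMSCl, imidazole, DMF, 0 °C → rt
Reagents that add atoms: chlorotrimethylsilane, C[Si](C)(C)Cl
Why: Silylation of the tertiary alcohol removes the acidic OH before enolate chemistry and adds bulk at C12, which disfavours the 7E geometry later.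

**Step 8**
Reactants: 10, methyl hex-5-enoate; 11, (E)-crotonaldehyde (excess)
Product: 12, methyl (E)-7-oxohept-5-enoate
Conditions: Hoveyda–Grubbs II (3 mol %), CH2Cl2, 40 °C
Reagents that add atoms: none
Why: Olefin cross-metathesis of a terminal alkene with an enal gives the E-enal under thermodynamic control (propene lost), setting the 5E geometry.

**Step 9**
Reactants: 9; 12
Product: 13, methyl (5E)-7-[(2S)-4-bromo-2-[(Z)-oct-2-en-1-yl]-5-oxo-2-(trimethylsilyloxy)cyclopent-3-en-1-yl]-7-hydroxyhept-5-enoate (diastereomer mixture at C7/C8, inconsequential)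
Conditions: LDA, THF, –78 °C; then 12, –78 °C; AcOH quench
Reagents that add atoms: none
Why: Kinetic α′-lithium enolate (C8 is the only enolisable position) undergoes 1,2-aldol addition to the enal; the new C7/C8 stereocentres are destroyed in step 10.

**Step 10**
Reactants: 13
Product: 14, methyl (5E,7Z)-7-[(2R)-4-bromo-2-[(Z)-oct-2-en-1-yl]-5-oxo-2-(trimethylsilyloxy)cyclopent-3-en-1-ylidene]hept-5-enoate (separated from its 7E isomer)
Conditions: MsCl, Et3N, DMAP (cat.), CH2Cl2, –20 → 0 °C; subdued light
Reagents that add atoms: none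
Why: Mesylation and E1cB elimination give the cross-conjugated dienone as a 7Z/7E mixture (A(1,3) strain against the quaternary C12 makes 7Z competitive); the selectivity is not reliably predictable, so 7Z is isolated by chromatography.

**Step 11**
Reactants: 14
Product: 15, bromovulone III, methyl (5E,7Z)-7-[(2R)-4-bromo-2-hydroxy-2-[(Z)-oct-2-en-1-yl]-5-oxocyclopent-3-en-1-ylidene]hept-5-enoate
Conditions: HF·pyridine, THF, 0 °C
Reagents that add atoms: none
Why: Mild acidic fluoride cleavage of the tertiary TMS ether leaves the methyl ester, bromodienone and olefin geometries intact.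

## Compound list

1 | (Z)-oct-2-en-1-ol | CCCCC/C=C\CO | starting material
2 | (Z)-1-chlorooct-2-ene | CCCCC/C=C\CCl | intermediate
3 | (R)-4-(tert-butyldimethylsilyloxy)cyclopent-2-en-1-one | O=C1C=C[C@H](O[Si](C)(C)C(C)(C)C)C1 | starting material
4 | (1S,4R)-4-(TBSO)-1-[(Z)-oct-2-enyl]cyclopent-2-en-1-ol | CCCCC/C=C\C[C@@]1(O)C=C[C@H](O[Si](C)(C)C(C)(C)C)C1 | intermediate
5 | (1S,4R)-1-[(Z)-oct-2-enyl]cyclopent-2-ene-1,4-diol | CCCCC/C=C\C[C@@]1(O)C=C[C@H](O)C1 | intermediate
6 | (S)-4-hydroxy-4-[(Z)-oct-2-enyl]cyclopent-2-en-1-one | CCCCC/C=C\C[C@@]1(O)C=CC(=O)C1 | intermediate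
7 | (1S,4S,5R)-4-hydroxy-4-[(Z)-oct-2-enyl]-6-oxabicyclo[3.1.0]hexan-2-one | CCCCC/C=C\C[C@@]1(O)[C@@H]2O[C@@H]2C(=O)C1 | intermediate
8 | (S)-2-bromo-4-hydroxy-4-[(Z)-oct-2-enyl]cyclopent-2-en-1-one | CCCCC/C=C\C[C@@]1(O)C=C(Br)C(=O)C1 | intermediate
9 | (S)-2-bromo-4-[(Z)-oct-2-enyl]-4-(trimethylsilyloxy)cyclopent-2-en-1-one | CCCCC/C=C\C[C@@]1(O[Si](C)(C)C)C=C(Br)C(=O)C1 | intermediate
10 | methyl hex-5-enoate | C=CCCCC(=O)OC | starting material
11 | (E)-crotonaldehyde | C/C=C/C=O | starting material
12 | methyl (E)-7-oxohept-5-enoate | O=C/C=C/CCCC(=O)OC | intermediate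
13 | aldol adduct (C7/C8 diastereomer mixture) | CCCCC/C=C\C[C@@]1(O[Si](C)(C)C)C=C(Br)C(=O)C1C(O)/C=C/CCCC(=O)OC | intermediate
14 | 12-O-TMS bromovulone III | CCCCC/C=C\C[C@@]1(O[Si](C)(C)C)C=C(Br)C(=O)/C1=C\C=C\CCCC(=O)OC | intermediate
15 | bromovulone III | CCCCC/C=C\C[C@@]1(O)C=C(Br)C(=O)/C1=C\C=C\CCCC(=O)OC | target

## Totals

Total steps: 11. Longest linear sequence: 10 (steps 1–7, 9–11).

## Three steps most likely to fail

1. **Step 10 (7Z geometry).** The E1cB dehydration may favour 7E. Fallback: build C7=C8 by olefination instead. Convert 9 to its C8 bis(trifluoroethyl) β-keto phosphonate (enol phosphate, then LDA 1,3-phosphorus shift) and run a Still–Gennari-type Z-selective Horner–Wadsworth–Emmons reaction with 12, which places C6 syn to the ketone.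

2. **Step 2 (allylbarium addition).** Risks are α/γ regiochemistry, Z retention, and facial selectivity on the enone. Fallback: avoid ambident allyl metals. Add tert-butyl lithioacetate 1,2 to 3 (anti to OTBS), protect the tertiary alcohol, reduce the ester to the aldehyde with DIBAL, and form the 14Z olefin by salt-free Wittig reaction with n-hexylidenetriphenylphosphorane.

3. **Step 6 (HBr opening/dehydration).** The tertiary alcohol and Z olefin are exposed to strong acid, and dehydration may stall at the bromohydrin. Fallback: replace the Brønsted-acid step with Lewis-acid opening (MgBr2·OEt2) to the trans-bromohydrin followed by base-mediated β-elimination (MsCl/Et3N). If the olefin still interferes, brominate the enone with Br2/Et3N before the side-chain olefin exists, using the Wittig variant above.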